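Everything rests on disconnecting the Cb–C1' bond of the two-carbon tether (Ca attached to C2 of pyranone ring C, Cb attached to C1' of ring B). One Mizoroki–Heck coupling joins a 2-vinylchromone to unprotected 5-iodo-2-methoxyphenol, and hydrogenation of the styryl alkene then gives the target. Two features are used: the tether carbon C1' of ring B stands para to the C4' methoxy group and meta to the C3' hydroxyl, where iodoguaiacol carries its iodine; and an unsaturated Ca=Cb unit is conjugated through C2=C3 with the C4 ketone, which sends the aryl group to terminal Cb. The vinylchromone derives from a 2-formylchromone assembled with an acetal ester.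

Key step: step 4

Remark: the 1,3-dione of step 1 is written as its diketo form, although it should exist mainly as enol and cyclic hemiketal tautomers; this does not change the chemistry.

Step 1
Reactants: 1 1-(2-hydroxy-4,5-dimethoxyphenyl)ethanone; 2 ethyl 2,2-diethoxyacetate
Product: 3 4,4-diethoxy-1-(2-hydroxy-4,5-dimethoxyphenyl)butane-1,3-dione
Conditions: NaH (3.5 equiv), THF, reflux; then 1 M HCl to pH 5, 0 °C; crude product used directly
Reagents that add atoms: none
Why: Crossed Claisen condensation: NaH turns 1 into its phenoxide–enolate dianion, which is C-acylated by ester 2 (an ester that does not self-condense under these conditions), and deprotonation of the resulting 1,3-dione drives the reaction; the acetal carbon delivers Ca already at the aldehyde oxidation level, so no later oxidation of a methyl group is needed.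

Step 2
Reactants: 3 4,4-diethoxy-1-(2-hydroxy-4,5-dimethoxyphenyl)butane-1,3-dione
Product: 5 6,7-dimethoxy-4-oxo-4H-chromene-2-carbaldehyde, via chromone diethyl acetal 4 (not isolated)
Conditions: AcOH, conc. HCl, 60 °C; then H2O, 90 °C; product dried by azeotropic distillation from toluene
Reagents that add atoms: water, O
Why: Acid-catalysed cyclodehydration of an o-hydroxyaryl 1,3-dione (the phenol oxygen adds to the C3 ketone of the dione and water is lost, the classical chromone closure) gives acetal 4, whose diethyl acetal is then hydrolysed by the aqueous acid; the methyl ethers and the pyranone are stable to HCl in AcOH.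

Step 3
Reactants: 5 6,7-dimethoxy-4-oxo-4H-chromene-2-carbaldehyde
Product: 6 2-ethenyl-6,7-dimethoxy-4H-chromen-4-one
Conditions: Ph3PCH3Br (1.1 equiv), NaN(SiMe3)2 (1.05 equiv), THF, 0 °C; ylide solution added to 5, THF, −78 to 0 °C; product kept cold and used promptly
Reagents that add atoms: methyltriphenylphosphonium bromide, C[P+](c1ccccc1)(c1ccccc1)c1ccccc1.[Br-]
Why: Wittig methylenation: the non-stabilised ylide adds to the strongly electrophilic 2-formyl group much faster than to the vinylogous-ester carbonyl C4 or to C2, and collapse of the oxaphosphetane gives the terminal alkene; adding the ylide to the aldehyde at low temperature without excess keeps base away from the Michael-acceptor product.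

Step 4
Reactants: 6 2-ethenyl-6,7-dimethoxy-4H-chromen-4-one (1.2 equiv); 7 5-iodo-2-methoxyphenol
Product: 8 2-[(E)-2-(3-hydroxy-4-methoxyphenyl)ethenyl]-6,7-dimethoxy-4H-chromen-4-one
Conditions: Pd(OAc)2 (5 mol %), P(o-tol)3 (10 mol %), Et3N (2.5 equiv), DMF, 80 °C, N2
Reagents that add atoms: none
Why: Pd(OAc)2 is reduced in the flask to zerovalent palladium, which inserts into the C–I bond of 7; the aryl palladium iodide coordinates the vinyl group of 6, migratory insertion places the aryl group on Cb and palladium on Ca, and syn β-hydride elimination followed by transfer of HI to Et3N releases the E alkene and the catalyst. This is a Mizoroki–Heck reaction of the kind established for aryl iodides, unprotected iodophenols among them, on acrylates, vinyl ketones and vinyl-substituted electron-poor heteroarenes. No ring is closed and no stereocentre is formed, so neither a mode of closure nor a stereocontrol element is involved. The step needs regioselectivity for Cb over Ca, which the substrate secures because Ca=Cb is polarised through C2=C3 towards the C4 carbonyl as in an acrylate and because Ca is the more hindered carbon. It also needs C–C coupling to outrun addition of the phenol oxygen to Cb, which the weak amine base secures by leaving the phenol un-ionised. The E geometry follows from the syn elimination but is immaterial, as the alkene is saturated in step 5.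

Step 5
Reactants: 8 2-[(E)-2-(3-hydroxy-4-methoxyphenyl)ethenyl]-6,7-dimethoxy-4H-chromen-4-one
Product: 9 2-[2-(3-hydroxy-4-methoxyphenyl)ethyl]-6,7-dimethoxy-4H-chromen-4-one
Conditions: H2 (1 atm), 10% Pd/C, EtOAc–MeOH, rt; stopped after uptake of 1 equiv H2
Reagents that add atoms: none
Why: Heterogeneous catalytic hydrogenation: the disubstituted styryl alkene should be reduced much faster than the C2=C3 bond, which is trisubstituted and deactivated as part of a vinylogous ester, so stopping after one equivalent of H2 should give the 2-(2-arylethyl)chromone; aryl ethers, the phenol and the ketone are inert under these conditions.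

Compound list
1 | 1-(2-hydroxy-4,5-dimethoxyphenyl)ethanone | CC(=O)c1cc(OC)c(OC)cc1O | starting material
2 | ethyl 2,2-diethoxyacetate | CCOC(=O)C(OCC)OCC | starting material
3 | 4,4-diethoxy-1-(2-hydroxy-4,5-dimethoxyphenyl)butane-1,3-dione | CCOC(OCC)C(=O)CC(=O)c1cc(OC)c(OC)cc1O | intermediate
4 | 2-(diethoxymethyl)-6,7-dimethoxy-4H-chromen-4-one | CCOC(OCC)c1cc(=O)c2cc(OC)c(OC)cc2o1 | intermediate (not isolated)
5 | 6,7-dimethoxy-4-oxo-4H-chromene-2-carbaldehyde | O=Cc1cc(=O)c2cc(OC)c(OC)cc2o1 | intermediate
6 | 2-ethenyl-6,7-dimethoxy-4H-chromen-4-one | C=Cc1cc(=O)c2cc(OC)c(OC)cc2o1 | intermediate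
7 | 5-iodo-2-methoxyphenol | COc1ccc(I)cc1O | starting material
8 | 2-[(E)-2-(3-hydroxy-4-methoxyphenyl)ethenyl]-6,7-dimethoxy-4H-chromen-4-one | COc1ccc(/C=C/c2cc(=O)c3cc(OC)c(OC)cc3o2)cc1O | intermediate
9 | 2-[2-(3-hydroxy-4-methoxyphenyl)ethyl]-6,7-dimethoxy-4H-chromen-4-one | COc1ccc(CCc2cc(=O)c3cc(OC)c(OC)cc3o2)cc1O | target

Total step count: 5
Longest linear sequence: 5 steps (1 → 3 → 5 → 6 → 8 → 9)

Steps most likely to fail

Step 4. Conjugate addition of the phenol oxygen or of the amine to Cb, or thermal oligomerisation of the vinyl pyranone, may outrun the coupling, and palladium may precipitate before turnover is complete. The fallback makes the Ca=Cb bond by condensation instead of the Cb–C1' bond by coupling. It sets out from 1: Claisen condensation with ethyl acetate (NaH, THF, reflux) should give 1-(2-hydroxy-4,5-dimethoxyphenyl)butane-1,3-dione F1, and HCl in AcOH should close it to 6,7-dimethoxy-2-methyl-4H-chromen-4-one F2. Vinylogous aldol condensation of F2 with purchasable 3-(benzyloxy)-4-methoxybenzaldehyde (NaOEt, EtOH, rt) should give 2-[(E)-2-(3-benzyloxy-4-methoxyphenyl)ethenyl]-6,7-dimethoxy-4H-chromen-4-one F3. Hydrogenation of F3 over 10% Pd/C saturates the alkene and removes the benzyl group in the same operation, and the fallback comes back to the route at 9.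

Step 3. The ylide is a strong carbon nucleophile and base, so conjugate attack on C2 of the pyranone or on the vinyl group of the product may compete with carbonyl addition, and the product may oligomerise during isolation. The fallback unveils the vinyl group by elimination and needs no aldehyde. It sets out from 1: Claisen condensation with ethyl 3-(dimethylamino)propanoate (NaH, THF, reflux) should give 5-(dimethylamino)-1-(2-hydroxy-4,5-dimethoxyphenyl)pentane-1,3-dione F4, and HCl in AcOH followed by basification should give 2-[2-(dimethylamino)ethyl]-6,7-dimethoxy-4H-chromen-4-one F5. Quaternisation with MeI in acetone should give 2-(6,7-dimethoxy-4-oxo-4H-chromen-2-yl)-N,N,N-trimethylethanaminium iodide F6. K2CO3 in MeCN at rt should then remove the acidic Ca proton and expel trimethylamine from Cb (Hofmann-type E1cB elimination), and the fallback comes back to the route at 6.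

Step 5. The two alkenes are distinguished only by rate, so reduction may continue into the C2=C3 bond of the pyranone once the styryl alkene is consumed. The fallback builds the saturated tether directly by the classical Claisen route to 2-(2-arylethyl)chromones and avoids any alkene. Purchasable 3-(3-hydroxy-4-methoxyphenyl)propanoic acid is esterified (MeOH, cat. H2SO4) to methyl 3-(3-hydroxy-4-methoxyphenyl)propanoate F7. Setting out from 1, Claisen condensation with F7 (NaH, 5 equiv, THF, reflux) should give 1-(2-hydroxy-4,5-dimethoxyphenyl)-5-(3-hydroxy-4-methoxyphenyl)pentane-1,3-dione F8, and cyclodehydration with HCl in AcOH comes back to the route at 9.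

Further compounds
F1 | step 4 | 1-(2-hydroxy-4,5-dimethoxyphenyl)butane-1,3-dione | CC(=O)CC(=O)c1cc(OC)c(OC)cc1O
F2 | step 4 | 6,7-dimethoxy-2-methyl-4H-chromen-4-one | Cc1cc(=O)c2cc(OC)c(OC)cc2o1
F3 | step 4 | 2-[(E)-2-(3-benzyloxy-4-methoxyphenyl)ethenyl]-6,7-dimethoxy-4H-chromen-4-one | COc1ccc(/C=C/c2cc(=O)c3cc(OC)c(OC)cc3o2)cc1OCc1ccccc1
F4 | step 3 | 5-(dimethylamino)-1-(2-hydroxy-4,5-dimethoxyphenyl)pentane-1,3-dione | CN(C)CCC(=O)CC(=O)c1cc(OC)c(OC)cc1O
F5 | step 3 | 2-[2-(dimethylamino)ethyl]-6,7-dimethoxy-4H-chromen-4-one | CN(C)CCc1cc(=O)c2cc(OC)c(OC)cc2o1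
F6 | step 3 | 2-(6,7-dimethoxy-4-oxo-4H-chromen-2-yl)-N,N,N-trimethylethanaminium iodide | C[N+](C)(C)CCc1cc(=O)c2cc(OC)c(OC)cc2o1.[I-]
F7 | step 5 | methyl 3-(3-hydroxy-4-methoxyphenyl)propanoate | COC(=O)CCc1ccc(OC)c(O)c1
F8 | step 5 | 1-(2-hydroxy-4,5-dimethoxyphenyl)-5-(3-hydroxy-4-methoxyphenyl)pentane-1,3-dione | COc1ccc(CCC(=O)CC(=O)c2cc(OC)c(OC)cc2O)cc1O
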